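Ring A of the chromone (C4a, C5, C6, C7, C8, C8a) bears oxygen on the alternating carbons C5, C7 and C8a, the signature of a folded polyketide chain. It is therefore disconnected at C4a–C5 to a monocyclic 4-pyranone that carries the 4-silyloxyphenoxy group at one α-carbon and a CH2–CO–CH2–CO2Me arm at the other. A single base-mediated operation lets the vinylogous enolate of this arm acylate the pyranone β-carbon with the terminal ester, closes the carbocycle and aromatises it to the 5,7-dihydroxychromone with the 2-aryloxy unit already installed. Selective 7-O-prenylation and fluoride desilylation then finish the synthesis.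

Key step: step 7

Remark: the target has no stereocentre and no stereogenic double bond (the prenyl alkene carries two identical methyl groups), so it is one achiral compound and no configuration has to be set.
Remark: the 4'-oxygen is carried as a triisopropylsilyl ether because this group tolerates phenoxide, organolithium and amidine bases; oxygen salts of a product that are only acidified in the work-up are not numbered separately.

Step 1
Reactants: 1 hydroquinone
Product: 2 4-(triisopropylsilyloxy)phenol
Conditions: TIPSCl (1.0 equiv), imidazole (2.2 equiv), 1 (3 equiv), DMF, 0 °C → rt; excess 1 removed by aqueous wash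
Reagents that add atoms: triisopropylsilyl chloride, CC(C)[Si](Cl)(C(C)C)C(C)C
Why: Imidazole-mediated silyl ether formation on a symmetric diphenol used in excess should give mainly the mono-ether, and the water-soluble diol is easily washed out.

Step 2
Reactants: 2 4-(triisopropylsilyloxy)phenol; 3 trichloroethylene
Product: 5 {4-[(E)-1,2-dichloroethenyloxy]phenoxy}triisopropylsilane, via dichloroacetylene 4 (not isolated)
Conditions: KH (1.5 equiv), THF, 0 °C; then 3 (1.1 equiv), −40 °C → rt
Reagents that add atoms: none
Why: Base-induced dehydrochlorination of trichloroethylene gives dichloroacetylene, to which the potassium phenoxide adds in anti fashion (the standard phenol/trichloroethylene route to 1,2-dichlorovinyl ethers); the E geometry is lost in the next step and is of no consequence.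

Step 3
Reactants: 5 {4-[(E)-1,2-dichloroethenyloxy]phenoxy}triisopropylsilane
Product: 8 [4-(ethynyloxy)phenoxy]triisopropylsilane, via aryl chloroethynyl ether 6 (not isolated), via lithium aryloxyacetylide 7 (not isolated)
Conditions: n-BuLi (2.3 equiv), THF, −78 → −40 °C; H2O quench at −78 °C; used at once as a cold solution
Reagents that add atoms: none
Why: Deprotonation and β-elimination of chloride give the chloroalkynyl ether, chlorine–lithium exchange gives the acetylide, and low-temperature protonation should give the terminal aryl ynol ether (the established dichlorovinyl ether to ynol ether conversion).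

Step 4
Reactants: 8 [4-(ethynyloxy)phenoxy]triisopropylsilane; 9 2,2,6-trimethyl-4H-1,3-dioxin-4-one
Product: 11 2-methyl-6-[4-(triisopropylsilyloxy)phenoxy]-4H-pyran-4-one, via acetylketene 10 (not isolated)
Conditions: 9 (2 equiv, added over 1 h), toluene, 110 °C
Reagents that add atoms: none
Why: Thermal retro-[4+2] of the dioxinone releases acetylketene, which should be trapped by the electron-rich alkyne in a hetero-Diels–Alder cycloaddition; polarity matching (alkyne CH to the ketene carbon, acetyl oxygen to the aryloxy-bearing carbon) places the aryloxy group next to the ring oxygen.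

Step 5
Reactants: 11 2-methyl-6-[4-(triisopropylsilyloxy)phenoxy]-4H-pyran-4-one
Product: 13 {4-oxo-6-[4-(triisopropylsilyloxy)phenoxy]-4H-pyran-2-yl}acetic acid, via lithium dienolate 12 (not isolated)
Conditions: LiHMDS (1.15 equiv), THF, −78 °C; cannulated into CO2-saturated THF, −78 °C; cold dilute HCl to pH 3; no heating
Reagents that add atoms: carbon dioxide, O=C=O
Why: Lateral (vinylogous) deprotonation of a 2-methyl-4-pyranone by a hindered amide gives the extended enolate, which should be carboxylated at the exocyclic carbon because this restores the pyranone; inverse addition into excess CO2 limits proton transfer from the product.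

Step 6
Reactants: 13 {4-oxo-6-[4-(triisopropylsilyloxy)phenoxy]-4H-pyran-2-yl}acetic acid
Product: 16 methyl 3-oxo-4-{4-oxo-6-[4-(triisopropylsilyloxy)phenoxy]-4H-pyran-2-yl}butanoate, via acyl imidazolide 14 (not isolated), via acylmalonic half-ester 15 (not isolated)
Conditions: CDI (1.1 equiv), THF, 0 °C → rt; then KO2CCH2CO2Me (2 equiv), MgCl2 (2 equiv), Et3N (3 equiv), THF, rt; cold dilute HCl
Reagents that add atoms: potassium methyl malonate, COC(=O)CC(=O)[O-].[K+]
Why: Masamune–Brooks homologation: the acyl imidazolide is C-acylated by the magnesium enolate of the malonate half-ester and the adduct loses CO2 to give the β-keto ester under nearly neutral conditions.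

Step 7
Reactants: 16 methyl 3-oxo-4-{4-oxo-6-[4-(triisopropylsilyloxy)phenoxy]-4H-pyran-2-yl}butanoate
Product: 18 5,7-dihydroxy-2-[4-(triisopropylsilyloxy)phenoxy]-4H-chromen-4-one, via triketone tautomer 17 (not isolated)
Conditions: DBU (3 equiv), 4 Å MS, THF (0.02 M), rt → 60 °C; aq. citric acid work-up
Reagents that add atoms: none
Why: DBU equilibrates the acidic sites of the arm, and the anion at the CH2 between the ketone and pyranone C2 is an extended dienolate whose α-carbon, pyranone C3 (the future C4a), adds to the ester carbonyl (the future C5); loss of methoxide gives trione 17, which should tautomerise to the phloroglucinol-type ring of 18. The closest known reaction type is the biomimetic Claisen (Dieckmann-type) cyclisation of β,δ-dicarbonyl ester chains to phloroglucinol rings. Ring A closes by a 6-exo-trig (enolendo) attack on the ester carbon, forming the C4a–C5 bond. No stereocentre is created. The step needs C-acylation through the dienolate α-carbon and no attack at the aryloxy-bearing carbon: the first is secured by geometry, since pyranone C3 is the only nucleophilic carbon that reaches the ester through a six-membered transition state (closure from the side-chain carbons would give four-membered rings, and an aldol onto the pyranone carbonyl would need a bridgehead alkene), the second by the non-nucleophilic amidine, high dilution and sieves that take up the methanol released. Aromatisation and deprotonation of the acidic 7-OH should make the sequence irreversible.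

Step 8
Reactants: 18 5,7-dihydroxy-2-[4-(triisopropylsilyloxy)phenoxy]-4H-chromen-4-one; 19 prenyl bromide
Product: 20 5-hydroxy-7-[(3-methylbut-2-en-1-yl)oxy]-2-[4-(triisopropylsilyloxy)phenoxy]-4H-chromen-4-one
Conditions: 19 (1.1 equiv), K2CO3 (1.2 equiv), acetone, rt → 40 °C
Reagents that add atoms: none
Why: Williamson etherification should occur at the more acidic, unchelated 7-OH, because the 5-OH is held in a hydrogen bond to the C4 carbonyl and is far less nucleophilic under weak carbonate base.

Step 9
Reactants: 20 5-hydroxy-7-[(3-methylbut-2-en-1-yl)oxy]-2-[4-(triisopropylsilyloxy)phenoxy]-4H-chromen-4-one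
Product: 21 5-hydroxy-2-(4-hydroxyphenoxy)-7-[(3-methylbut-2-en-1-yl)oxy]-4H-chromen-4-one
Conditions: TBAF (1.2 equiv), AcOH (1.5 equiv), THF, 0 °C
Reagents that add atoms: none
Why: Fluoride-induced cleavage of the aryl silyl ether; acetic acid buffering keeps the liberated phenol protonated so that it does not add to C2 of another chromone, and the prenyl ether and enol ether linkage are untouched.

Compound list
1 | hydroquinone | Oc1ccc(O)cc1 | starting material
2 | 4-(triisopropylsilyloxy)phenol | CC(C)[Si](Oc1ccc(O)cc1)(C(C)C)C(C)C | intermediate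
3 | trichloroethylene | ClC=C(Cl)Cl | starting material
4 | dichloroacetylene | ClC#CCl | intermediate
5 | {4-[(E)-1,2-dichloroethenyloxy]phenoxy}triisopropylsilane | Cl/C=C(/Cl)Oc1ccc(O[Si](C(C)C)(C(C)C)C(C)C)cc1 | intermediate
6 | [4-(chloroethynyloxy)phenoxy]triisopropylsilane | ClC#COc1ccc(O[Si](C(C)C)(C(C)C)C(C)C)cc1 | intermediate
7 | lithium [4-(triisopropylsilyloxy)phenoxy]acetylide | [Li]C#COc1ccc(O[Si](C(C)C)(C(C)C)C(C)C)cc1 | intermediate
8 | [4-(ethynyloxy)phenoxy]triisopropylsilane | C#COc1ccc(O[Si](C(C)C)(C(C)C)C(C)C)cc1 | intermediate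
9 | 2,2,6-trimethyl-4H-1,3-dioxin-4-one | CC1=CC(=O)OC(C)(C)O1 | starting material
10 | acetylketene (3-oxobut-1-en-1-one) | CC(=O)C=C=O | intermediate
11 | 2-methyl-6-[4-(triisopropylsilyloxy)phenoxy]-4H-pyran-4-one | Cc1cc(=O)cc(Oc2ccc(O[Si](C(C)C)(C(C)C)C(C)C)cc2)o1 | intermediate
12 | lithium 2-methylidene-6-[4-(triisopropylsilyloxy)phenoxy]-2H-pyran-4-olate | [Li]OC1=CC(=C)OC(Oc2ccc(O[Si](C(C)C)(C(C)C)C(C)C)cc2)=C1 | intermediate
13 | {4-oxo-6-[4-(triisopropylsilyloxy)phenoxy]-4H-pyran-2-yl}acetic acid | OC(=O)Cc1cc(=O)cc(Oc2ccc(O[Si](C(C)C)(C(C)C)C(C)C)cc2)o1 | intermediate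
14 | 1-({4-oxo-6-[4-(triisopropylsilyloxy)phenoxy]-4H-pyran-2-yl}acetyl)imidazole | O=C(Cc1cc(=O)cc(Oc2ccc(O[Si](C(C)C)(C(C)C)C(C)C)cc2)o1)n1ccnc1 | intermediate
15 | 2-(methoxycarbonyl)-3-oxo-4-{4-oxo-6-[4-(triisopropylsilyloxy)phenoxy]-4H-pyran-2-yl}butanoic acid | COC(=O)C(C(=O)O)C(=O)Cc1cc(=O)cc(Oc2ccc(O[Si](C(C)C)(C(C)C)C(C)C)cc2)o1 | intermediate
16 | methyl 3-oxo-4-{4-oxo-6-[4-(triisopropylsilyloxy)phenoxy]-4H-pyran-2-yl}butanoate | COC(=O)CC(=O)Cc1cc(=O)cc(Oc2ccc(O[Si](C(C)C)(C(C)C)C(C)C)cc2)o1 | intermediate
17 | 2-[4-(triisopropylsilyloxy)phenoxy]-6,8-dihydro-4H-chromene-4,5,7-trione | O=C1CC(=O)c2c(C1)oc(Oc1ccc(O[Si](C(C)C)(C(C)C)C(C)C)cc1)cc2=O | intermediate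
18 | 5,7-dihydroxy-2-[4-(triisopropylsilyloxy)phenoxy]-4H-chromen-4-one | CC(C)[Si](Oc1ccc(Oc2cc(=O)c3c(O)cc(O)cc3o2)cc1)(C(C)C)C(C)C | intermediate
19 | prenyl bromide (1-bromo-3-methylbut-2-ene) | CC(C)=CCBr | starting material
20 | 5-hydroxy-7-[(3-methylbut-2-en-1-yl)oxy]-2-[4-(triisopropylsilyloxy)phenoxy]-4H-chromen-4-one | CC(C)=CCOc1cc(O)c2c(=O)cc(Oc3ccc(O[Si](C(C)C)(C(C)C)C(C)C)cc3)oc2c1 | intermediate
21 | 5-hydroxy-2-(4-hydroxyphenoxy)-7-[(3-methylbut-2-en-1-yl)oxy]-4H-chromen-4-one | CC(C)=CCOc1cc(O)c2c(=O)cc(Oc3ccc(O)cc3)oc2c1 | target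

Total step count: 9. Longest linear sequence: 9 steps (1 → 21); 3, 9 and 19 enter as commercial building blocks.

Steps most likely to fail

Step 7. The ring closure may stall because the arm is held as its unreactive β-keto ester enolate, or methoxide or the amidine may add at the aryloxy-bearing carbon and expel the aryl ether. The fallback sets out from 2 and comes back at 18; it builds ring A first and forms the aryl ether bond last. Commercial 1-[2,4-bis(benzyloxy)-6-hydroxyphenyl]ethanone F1 would be condensed with CS2 and t-BuOK in THF to 5,7-bis(benzyloxy)-4-hydroxy-2H-chromene-2-thione F2. S-Methylation (MeI, K2CO3, acetone) would give 5,7-bis(benzyloxy)-2-(methylsulfanyl)-4H-chromen-4-one F3, and oxidation (mCPBA, CH2Cl2) 5,7-bis(benzyloxy)-2-(methylsulfonyl)-4H-chromen-4-one F4. Addition–elimination with phenol 2 (K2CO3, MeCN) should then give 5,7-bis(benzyloxy)-2-[4-(triisopropylsilyloxy)phenoxy]-4H-chromen-4-one F5, and hydrogenolysis of both benzyl ethers (H2, Pd/C, EtOAc) would return to 18.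

Step 4. The terminal ynol ether may oligomerise at 110 °C faster than it is trapped, or the ketene may be captured in a [2+2] mode that leads to an isomeric pyranone. The fallback sets out from 2 and comes back at 11; it makes the pyranone without any ynol ether. Commercial 4,4-bis(methylsulfanyl)but-3-en-2-one F6 would be acetylated at its methyl group (NaH, EtOAc, THF, reflux) to 6,6-bis(methylsulfanyl)hex-5-ene-2,4-dione F7. Acid-induced cyclisation (TFA, CH2Cl2) with loss of methanethiol should give 2-methyl-6-(methylsulfanyl)-4H-pyran-4-one F8, and oxidation (mCPBA) 2-methyl-6-(methylsulfonyl)-4H-pyran-4-one F9. Addition–elimination with phenol 2 (K2CO3, MeCN) would then give 11.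

Step 5. The amide base may metalate a ring C–H or add to the aryloxy-bearing carbon instead of deprotonating the methyl group, and the vinylogous β-keto acid may lose CO2 during work-up. The fallback sets out from 9 and 8 and comes back at 13; it carries the acetic acid arm through the cycloaddition. Dioxinone 9 would be carboxylated at its methyl group (LiHMDS 2 equiv, THF, −78 °C; Boc2O) to tert-butyl (2,2-dimethyl-4-oxo-4H-1,3-dioxin-6-yl)acetate F10. Heating F10 with ynol ether 8 (toluene, 110 °C) should give tert-butyl {4-oxo-6-[4-(triisopropylsilyloxy)phenoxy]-4H-pyran-2-yl}acetate F11. Cleavage of the tert-butyl ester (TFA, CH2Cl2, 0 °C, evaporation in the cold) would give 13 without an aqueous step.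

Further compounds
F1 | step 7 | 1-[2,4-bis(benzyloxy)-6-hydroxyphenyl]ethanone | CC(=O)c1c(O)cc(OCc2ccccc2)cc1OCc1ccccc1
F2 | step 7 | 5,7-bis(benzyloxy)-4-hydroxy-2H-chromene-2-thione | Oc1cc(=S)oc2cc(OCc3ccccc3)cc(OCc3ccccc3)c12
F3 | step 7 | 5,7-bis(benzyloxy)-2-(methylsulfanyl)-4H-chromen-4-one | CSc1cc(=O)c2c(OCc3ccccc3)cc(OCc3ccccc3)cc2o1
F4 | step 7 | 5,7-bis(benzyloxy)-2-(methylsulfonyl)-4H-chromen-4-one | CS(=O)(=O)c1cc(=O)c2c(OCc3ccccc3)cc(OCc3ccccc3)cc2o1
F5 | step 7 | 5,7-bis(benzyloxy)-2-[4-(triisopropylsilyloxy)phenoxy]-4H-chromen-4-one | CC(C)[Si](Oc1ccc(Oc2cc(=O)c3c(OCc4ccccc4)cc(OCc4ccccc4)cc3o2)cc1)(C(C)C)C(C)C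
F6 | step 4 | 4,4-bis(methylsulfanyl)but-3-en-2-one | CC(=O)C=C(SC)SC
F7 | step 4 | 6,6-bis(methylsulfanyl)hex-5-ene-2,4-dione | CC(=O)CC(=O)C=C(SC)SC
F8 | step 4 | 2-methyl-6-(methylsulfanyl)-4H-pyran-4-one | CSc1cc(=O)cc(C)o1
F9 | step 4 | 2-methyl-6-(methylsulfonyl)-4H-pyran-4-one | CS(=O)(=O)c1cc(=O)cc(C)o1
F10 | step 5 | tert-butyl (2,2-dimethyl-4-oxo-4H-1,3-dioxin-6-yl)acetate | CC(C)(C)OC(=O)CC1=CC(=O)OC(C)(C)O1
F11 | step 5 | tert-butyl {4-oxo-6-[4-(triisopropylsilyloxy)phenoxy]-4H-pyran-2-yl}acetate | CC(C)(C)OC(=O)Cc1cc(=O)cc(Oc2ccc(O[Si](C(C)C)(C(C)C)C(C)C)cc2)o1
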